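The earlier runs and the new flask were computed from invented constants, and the scatter is random.

- I had to say which flask, amber or green, ends with more target, and what fraction of the substrate charge each reaches.

| flask | substrate | reagent | free catalyst | remark | time |
|---|---|---|---|---|---|
| east | 0.20 M (fed, over 10 min) | 0.22 M | 9.4 mM | run made earlier; the fed solution adds 1.0 times the starting volume |  |
| north-west | 0.20 M (fed, over 10 min) | 0.22 M | 17 mM | run made earlier; the fed solution adds 1.0 times the starting volume |  |
| amber | 0.20 M | 0.220 M | 15 mM | everything together at the start, the whole solution of substrate included, so that from the start the volume is larger by 1.0 times the starting volume | 40 min |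
| green | 0.20 M (fed, over 10 min) | 0.220 M | 7.0 mM | the fed solution adds 1.0 times the starting volume | 40 min |

- east (time / min: target / %): 5.00: 6; 15.0: 19; 25.0: 28; 40.0: 44
- north-west (time / min: target / %): 5.00: 8; 15.0: 28; 25.0: 47; 40.0: 63

(readings scatter by 2 percentage points)

1. which one finishes higher in amount of target, in percent of the substrate charged ("neither" within 2 percentage points) (amber / green / neither)
2. amount of target at the end, in percent of the substrate charged, amber
3. amount of target at the end, in percent of the substrate charged, green

- charges are per starting volume, the dose included; the dosed solution carries all of it
- percentages count the whole charge, also what has not yet gone in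

- The substrate is the limiting reagent, with reagent charged at 1.10 times its amount. I treated the two as equal, as in step-growth kinetics, so target made over target missing, both as fractions of the charge, should rise straight with time.
- My first way replaced the steady feed by its mean: the whole charge dumped at half the dosing time, 5.00 min. The last readings then gave 0.0224 min⁻¹ for east and 0.0486 min⁻¹ for north-west.
- My second way needed no mean: I took the reciprocal of the missing fraction and differenced it between 15.0 min and 40.0 min, which gave 0.0220 min⁻¹ for east and 0.0526 min⁻¹ for north-west.
- East agreed. North-west parted by 0.00390 min⁻¹, but that is less than the 0.00417 min⁻¹ that the scatter of one reading moves it. So I could not convict the mean, and I kept the first way, which leans on one reading per run.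
- Amber's catalyst lies between the two runs, so I interpolated its pace, 0.0418 min⁻¹: the ratio of target made to target missing, gained per minute in the flask. Amber has no feed lag, so 40 min gave me 62.5%.
- Green's catalyst lies below east, so I scaled east in proportion to free catalyst, which gave 0.0167 min⁻¹. Counting 35.0 min from the mean charge in green, that gave 36.9%, so I put amber ahead.
- The forecast said amber, with amber at 61% and green at 35%, on the ground that “Dosing gains little here, and catalyst dominates”. Both of my figures stood above its figures.
- The flask gave amber, with amber at 62.9% and green at 36.3%.

    reagent + catalyst intermediate B → catalyst intermediate C (k = 9.50 M⁻¹ min⁻¹)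
    catalyst intermediate C ⇌ free catalyst + target (K = 0.110 M, k = 3.30 min⁻¹)
    substrate → decomposition product (k = 4.00 × 10⁻⁵ min⁻¹)
    catalyst intermediate A → catalyst intermediate B (k = 2.30 min⁻¹)
    substrate + free catalyst → catalyst intermediate A (k = 9.40 M⁻¹ min⁻¹)

- At 40.0 min, amber still held 32.5% of its substrate. Carried to 90.0 min on the amber flask, my pace of 0.0418 min⁻¹ gives 79.0%, and target in that flask stood at 88.1%.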